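**Retrosynthetic overview**
1. The tetronic acid ring is closed last, by Dieckmann cyclisation of α-propanoyloxy methyl ester 39 (from hydroxy ester 37).
2. The triene is cut at the central (E)-CH=CH bond: Wittig union of the western allylic tributylphosphonium salt 34 with the eastern (Z)-enal 20.
3. Eastern fragment: the Z-trisubstituted alkene is locked in a temporary dihydropyranone ring (acrylate ring-closing metathesis, then reductive opening). The C5 stereocentre and its C–C bond come from the key step, a Brown asymmetric methallylation of aldehyde 4.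
4. Western fragment: furan-3-yllithium plus 4-bromofuran-2-carbaldehyde, deoxygenation, lithiation/oxetane opening, then a stabilised Wittig for the (E)-trisubstituted alkene.
5. Ring order: both furans are bought; the dihydropyranone is formed and opened again; the tetronic acid ring is formed last.

Assumption: the target is the (5R)-4-hydroxyfuran-2(5H)-one tautomer with 2Z,4E,6E side-chain geometry as encoded, and catalogue items such as (+)-Ipc2BOMe, 3-bromofuran and 4-bromofuran-2-carbaldehyde count as commercially available.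

**Eastern fragment**

Step 1
Reactants: 1 (Z)-but-2-ene-1,4-diol
Product: 2 (Z)-1,4-bis[(4-methoxybenzyl)oxy]but-2-ene
Conditions: NaH (2.4 equiv.), PMBCl (2.3 equiv.), Bu4NI (cat.), THF/DMF, 0 °C → rt
Reagents that add atoms: 4-methoxybenzyl chloride, COc1ccc(CCl)cc1
Why: Williamson etherification of both primary allylic hydroxyls gives a symmetrical bis-ether that is a masked pair of aldehydes.

Step 2
Reactants: 2 (Z)-1,4-bis[(4-methoxybenzyl)oxy]but-2-ene
Product: 4 2-[(4-methoxybenzyl)oxy]acetaldehyde, via ozonide 3 (not isolated)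
Conditions: O3, CH2Cl2, −78 °C (Sudan Red 7B end point); PPh3, −78 °C → rt
Reagents that add atoms: ozone, [O-][O+]=O
Why: Ozonolysis of the symmetrical cis-alkene and reductive cleavage of the ozonide with PPh3 gives two equivalents of the α-alkoxy aldehyde without over-oxidation.

Step 3
Reactants: 4 2-[(4-methoxybenzyl)oxy]acetaldehyde; 5 (2-methylallyl)magnesium chloride
Product: 8 (2R)-1-[(4-methoxybenzyl)oxy]-4-methylpent-4-en-2-ol, via methallylborane 6 (not isolated), via borinate 7 (not isolated)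
Conditions: (+)-Ipc2BOMe [from (−)-α-pinene], 5, Et2O, −78 °C → rt; then 4, −78 °C, 3 h; 3 M NaOH, 30% H2O2, rt
Reagents that add atoms: none
Why: Brown asymmetric carbonyl allylation (methallylboration) through a chair Zimmerman–Traxler transition state, in which the (−)-α-pinene-derived Ipc ligands deliver the methallyl group to the Re face of the aldehyde, forms the C–C bond and sets the (R)-carbinol centre (typically ≥ 92% ee) that becomes C5 of the tetronic acid.

Step 4
Reactants: 8 (2R)-1-[(4-methoxybenzyl)oxy]-4-methylpent-4-en-2-ol; 9 acryloyl chloride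
Product: 10 (2R)-1-[(4-methoxybenzyl)oxy]-4-methylpent-4-en-2-yl prop-2-enoate
Conditions: Et3N, DMAP (cat.), CH2Cl2, −20 → 0 °C
Reagents that add atoms: none
Why: DMAP-catalysed O-acylation of the secondary alcohol installs the acrylate needed for ring closure without touching the stereocentre.

Step 5
Reactants: 10 (2R)-1-[(4-methoxybenzyl)oxy]-4-methylpent-4-en-2-yl prop-2-enoate
Product: 11 (6R)-6-{[(4-methoxybenzyl)oxy]methyl}-4-methyl-5,6-dihydro-2H-pyran-2-one
Conditions: second-generation Grubbs catalyst (H2IMes)(PCy3)Cl2Ru=CHPh (5–10 mol%), CH2Cl2 (0.005 M), 40 °C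
Reagents that add atoms: none
Why: Ring-closing olefin metathesis with loss of ethylene closes the six-membered unsaturated lactone, whose ring enforces the Z geometry of the new trisubstituted C=C bond.

Step 6
Reactants: 11 (6R)-6-{[(4-methoxybenzyl)oxy]methyl}-4-methyl-5,6-dihydro-2H-pyran-2-one
Product: 13 (2Z,5R)-6-[(4-methoxybenzyl)oxy]-3-methylhex-2-ene-1,5-diol, via lactol 12 (not isolated)
Conditions: iBu2AlH (4 equiv.), CH2Cl2, −78 → 0 °C; aq. KNaC4H4O6 (potassium sodium tartrate)
Reagents that add atoms: none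
Why: Exhaustive 1,2-reduction of the conjugated lactone by iBu2AlH (lactol, then the ring-opened hydroxy enal) gives the (Z)-allylic alcohol with the ring-derived alkene geometry intact.

Step 7
Reactants: 13 (2Z,5R)-6-[(4-methoxybenzyl)oxy]-3-methylhex-2-ene-1,5-diol
Product: 14 (2Z,5R)-1,5-bis[(tert-butyldimethylsilyl)oxy]-6-[(4-methoxybenzyl)oxy]-3-methylhex-2-ene
Conditions: TBSOTf (2.5 equiv.), 2,6-lutidine, CH2Cl2, −78 → 0 °C
Reagents that add atoms: tert-butyldimethylsilyl trifluoromethanesulfonate, CC(C)(C)[Si](C)(C)OS(=O)(=O)C(F)(F)F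
Why: Silyl triflate silylation protects both hydroxyls in one operation as TBS ethers that can later be told apart by their primary allylic versus hindered secondary environment.

Step 8
Reactants: 14 (2Z,5R)-1,5-bis[(tert-butyldimethylsilyl)oxy]-6-[(4-methoxybenzyl)oxy]-3-methylhex-2-ene
Product: 15 (2R,4Z)-2,6-bis[(tert-butyldimethylsilyl)oxy]-4-methylhex-4-en-1-ol
Conditions: DDQ (1.3 equiv.), CH2Cl2/pH 7 phosphate buffer (10:1), 0 °C
Reagents that add atoms: none
Why: Oxidative PMB ether cleavage by DDQ (benzylic oxocarbenium ion hydrolysed by water) is orthogonal to TBS ethers and to the isolated alkene.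

Step 9
Reactants: 15 (2R,4Z)-2,6-bis[(tert-butyldimethylsilyl)oxy]-4-methylhex-4-en-1-ol
Product: 17 (2R,4Z)-2,6-bis[(tert-butyldimethylsilyl)oxy]-4-methylhex-4-enoic acid, via aldehyde 16 (not isolated)
Conditions: TEMPO (0.2 equiv.), PhI(OAc)2 (2.5 equiv.), MeCN/H2O (1:1), 0 °C → rt
Reagents that add atoms: water, O
Why: Oxoammonium (TEMPO/PhI(OAc)2) oxidation takes the primary alcohol through the aldehyde hydrate to the carboxylic acid without epimerising the α-silyloxy centre or touching the alkene.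

Step 10
Reactants: 17 (2R,4Z)-2,6-bis[(tert-butyldimethylsilyl)oxy]-4-methylhex-4-enoic acid
Product: 18 methyl (2R,4Z)-2,6-bis[(tert-butyldimethylsilyl)oxy]-4-methylhex-4-enoate
Conditions: Me3SiCHN2, MeOH/toluene (1:4), 0 °C
Reagents that add atoms: trimethylsilyldiazomethane, C[Si](C)(C)C=[N+]=[N-]
Why: Methyl esterification by O-alkylation of the carboxylate with the diazomethane equivalent is neutral, so the α-stereocentre is untouched.

Step 11
Reactants: 18 methyl (2R,4Z)-2,6-bis[(tert-butyldimethylsilyl)oxy]-4-methylhex-4-enoate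
Product: 19 methyl (2R,4Z)-2-[(tert-butyldimethylsilyl)oxy]-6-hydroxy-4-methylhex-4-enoate
Conditions: PPTS (0.2 equiv.), MeOH, 0 °C → rt
Reagents that add atoms: none
Why: Acid-catalysed methanolysis (selective desilylation) removes the unhindered primary allylic TBS ether much faster than the hindered secondary TBS ether next to the electron-withdrawing ester.

Step 12
Reactants: 19 methyl (2R,4Z)-2-[(tert-butyldimethylsilyl)oxy]-6-hydroxy-4-methylhex-4-enoate
Product: 20 methyl (2R,4Z)-2-[(tert-butyldimethylsilyl)oxy]-4-methyl-6-oxohex-4-enoate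
Conditions: Dess–Martin periodinane (1.3 equiv.), NaHCO3, CH2Cl2, 0 °C, 30 min; used at once
Reagents that add atoms: none
Why: Buffered Dess–Martin oxidation converts the allylic alcohol into the enal quickly at 0 °C, which keeps the Z geometry from isomerising.

**Western fragment**

Step 13
Reactants: 21 3-bromofuran; 22 4-bromofuran-2-carbaldehyde
Product: 24 (4-bromofuran-2-yl)(furan-3-yl)methanol (racemic), via furan-3-yllithium 23 (not isolated)
Conditions: n-BuLi (1.0 equiv.), THF, −78 °C, 20 min; then 22, −78 °C; H2O quench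
Reagents that add atoms: none
Why: Bromine–lithium exchange at −78 °C gives furan-3-yllithium, whose 1,2-addition to the aldehyde is far faster than exchange with the second C–Br bond, and the new carbinol centre is racemic and removed in the next step.

Step 14
Reactants: 24 (4-bromofuran-2-yl)(furan-3-yl)methanol
Product: 25 4-bromo-2-(furan-3-ylmethyl)furan
Conditions: Et3SiH (3 equiv.), CF3CO2H (3 equiv., added last, dropwise), CH2Cl2, −40 → 0 °C
Reagents that add atoms: none
Why: Ionic hydrogenation, in which acid ionises the doubly heteroaryl-stabilised carbinol and Et3SiH traps the cation by hydride transfer, gives the bis-furylmethane and removes the racemic centre.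

Step 15
Reactants: 25 4-bromo-2-(furan-3-ylmethyl)furan; 26 oxetane
Product: 28 3-[5-(furan-3-ylmethyl)furan-3-yl]propan-1-ol, via furyllithium 27 (not isolated)
Conditions: n-BuLi (1.05 equiv.), THF, −78 °C, 15 min; then 26 (2 equiv.), BF3·OEt2 (1.5 equiv.), −78 °C; H2O quench
Reagents that add atoms: none
Why: Bromine–lithium exchange followed by BF3-promoted SN2 ring opening of oxetane by the aryllithium installs the three-carbon chain at C4 with unambiguous regiochemistry.

Step 16
Reactants: 28 3-[5-(furan-3-ylmethyl)furan-3-yl]propan-1-ol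
Product: 29 3-[5-(furan-3-ylmethyl)furan-3-yl]propanal
Conditions: Dess–Martin periodinane (1.3 equiv.), NaHCO3, CH2Cl2, 0 °C → rt
Reagents that add atoms: none
Why: Buffered Dess–Martin oxidation of the primary alcohol leaves the acid- and oxidant-sensitive furans untouched.

Step 17
Reactants: 29 3-[5-(furan-3-ylmethyl)furan-3-yl]propanal; 30 ethyl 2-(triphenylphosphoranylidene)propanoate
Product: 31 ethyl (2E)-5-[5-(furan-3-ylmethyl)furan-3-yl]-2-methylpent-2-enoate
Conditions: 30 (1.3 equiv.), CH2Cl2, rt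
Reagents that add atoms: none
Why: Wittig olefination with the stabilised α-methyl ylide gives the (E)-trisubstituted enoate (typically ≥ 95:5).

Step 18
Reactants: 31 ethyl (2E)-5-[5-(furan-3-ylmethyl)furan-3-yl]-2-methylpent-2-enoate
Product: 32 (2E)-5-[5-(furan-3-ylmethyl)furan-3-yl]-2-methylpent-2-en-1-ol
Conditions: iBu2AlH (2.5 equiv.), CH2Cl2, −78 °C; aq. KNaC4H4O6
Reagents that add atoms: none
Why: 1,2-Reduction of the conjugated ester by iBu2AlH gives the (E)-allylic alcohol without affecting alkene geometry.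

Step 19
Reactants: 32 (2E)-5-[5-(furan-3-ylmethyl)furan-3-yl]-2-methylpent-2-en-1-ol
Product: 33 4-[(3E)-5-bromo-4-methylpent-3-en-1-yl]-2-(furan-3-ylmethyl)furan
Conditions: CBr4 (1.3 equiv.), PPh3 (1.4 equiv.), CH2Cl2, 0 °C; used without storage
Reagents that add atoms: carbon tetrabromide, BrC(Br)(Br)Br
Why: Appel bromination converts the allylic alcohol into the bromide by SN2 displacement of the oxyphosphonium under neutral conditions that the furans tolerate.

Step 20
Reactants: 33 4-[(3E)-5-bromo-4-methylpent-3-en-1-yl]-2-(furan-3-ylmethyl)furan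
Product: 34 tributyl{(2E)-5-[5-(furan-3-ylmethyl)furan-3-yl]-2-methylpent-2-en-1-yl}phosphonium bromide
Conditions: PBu3 (1.2 equiv.), MeCN, rt
Reagents that add atoms: tributylphosphine, CCCCP(CCCC)CCCC
Why: SN2 quaternisation of tributylphosphine by the primary allylic bromide gives the phosphonium salt with retention of alkene geometry.

**Union and endgame**

Step 21
Reactants: 34 tributyl{(2E)-5-[5-(furan-3-ylmethyl)furan-3-yl]-2-methylpent-2-en-1-yl}phosphonium bromide; 20 methyl (2R,4Z)-2-[(tert-butyldimethylsilyl)oxy]-4-methyl-6-oxohex-4-enoate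
Product: 36 methyl (2R,4Z,6E,8E)-2-[(tert-butyldimethylsilyl)oxy]-11-[5-(furan-3-ylmethyl)furan-3-yl]-4,8-dimethylundeca-4,6,8-trienoate, via ylide 35 (not isolated)
Conditions: 34 (1.3 equiv.), KOtBu (1.25 equiv.), THF/toluene, 0 °C; then 20, −78 °C → rt
Reagents that add atoms: none
Why: Wittig olefination with an allylic tributylphosphonium ylide is strongly E-selective for the new disubstituted alkene, while the Z-alkene of the enal and the E-alkene of the ylide are carried through unchanged and the ester is not attacked at low temperature.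

Step 22
Reactants: 36 methyl (2R,4Z,6E,8E)-2-[(tert-butyldimethylsilyl)oxy]-11-[5-(furan-3-ylmethyl)furan-3-yl]-4,8-dimethylundeca-4,6,8-trienoate
Product: 37 methyl (2R,4Z,6E,8E)-11-[5-(furan-3-ylmethyl)furan-3-yl]-2-hydroxy-4,8-dimethylundeca-4,6,8-trienoate
Conditions: Bu4NF (1.5 equiv.), AcOH (1.5 equiv.), THF, 0 °C → rt
Reagents that add atoms: none
Why: Fluoride-mediated desilylation buffered with acetic acid frees the α-hydroxyl without base-induced epimerisation or damage to the triene.

Step 23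
Reactants: 37 methyl (2R,4Z,6E,8E)-11-[5-(furan-3-ylmethyl)furan-3-yl]-2-hydroxy-4,8-dimethylundeca-4,6,8-trienoate; 38 propanoic anhydride
Product: 39 methyl (2R,4Z,6E,8E)-11-[5-(furan-3-ylmethyl)furan-3-yl]-4,8-dimethyl-2-(propanoyloxy)undeca-4,6,8-trienoate
Conditions: 38 (2 equiv.), Et3N, DMAP (cat.), CH2Cl2, 0 °C
Reagents that add atoms: none
Why: DMAP-catalysed O-acylation installs the propanoate that supplies C2, C3 and the C3 methyl group of the tetronic acid.

Step 24
Reactants: 39 methyl (2R,4Z,6E,8E)-11-[5-(furan-3-ylmethyl)furan-3-yl]-4,8-dimethyl-2-(propanoyloxy)undeca-4,6,8-trienoate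
Product: 40 (5R)-5-{(2Z,4E,6E)-9-[5-(furan-3-ylmethyl)furan-3-yl]-2,6-dimethylnona-2,4,6-trien-1-yl}-4-hydroxy-3-methylfuran-2(5H)-one
Conditions: LiN(SiMe3)2 (2.2 equiv.), THF, −78 → 0 °C; then 1 M HCl to pH 3, 0 °C
Reagents that add atoms: none
Why: Dieckmann (intramolecular Claisen) condensation of the propanoate enolate onto the adjacent methyl ester closes the tetronic acid ring, driven by formation of the stabilised tetronate anion, and low temperature keeps the C5 stereocentre intact.

**Compound list**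

1 | (Z)-but-2-ene-1,4-diol | OC/C=C\CO | starting material
2 | (Z)-1,4-bis[(4-methoxybenzyl)oxy]but-2-ene | COc1ccc(COC/C=C\COCc2ccc(OC)cc2)cc1 | intermediate
3 | 3,5-bis{[(4-methoxybenzyl)oxy]methyl}-1,2,4-trioxolane (ozonide) | COc1ccc(COCC2OOC(COCc3ccc(OC)cc3)O2)cc1 | intermediate
4 | 2-[(4-methoxybenzyl)oxy]acetaldehyde | COc1ccc(COCC=O)cc1 | intermediate
5 | (2-methylallyl)magnesium chloride | CC(=C)C[Mg]Cl | starting material
6 | (2-methylallyl)diisopinocampheylborane, Ipc groups from (−)-α-pinene | CC(=C)CB([C@H]1C[C@H]2C[C@@H]([C@@H]1C)C2(C)C)[C@H]1C[C@H]2C[C@@H]([C@@H]1C)C2(C)C | intermediate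
7 | (2R)-1-[(4-methoxybenzyl)oxy]-4-methylpent-4-en-2-yl diisopinocampheylborinate | CC(=C)C[C@@H](OB([C@H]1C[C@H]2C[C@@H]([C@@H]1C)C2(C)C)[C@H]1C[C@H]2C[C@@H]([C@@H]1C)C2(C)C)COCc1ccc(OC)cc1 | intermediate
8 | (2R)-1-[(4-methoxybenzyl)oxy]-4-methylpent-4-en-2-ol | CC(=C)C[C@@H](O)COCc1ccc(OC)cc1 | intermediate
9 | acryloyl chloride | C=CC(=O)Cl | starting material
10 | (2R)-1-[(4-methoxybenzyl)oxy]-4-methylpent-4-en-2-yl prop-2-enoate | CC(=C)C[C@@H](OC(=O)C=C)COCc1ccc(OC)cc1 | intermediate
11 | (6R)-6-{[(4-methoxybenzyl)oxy]methyl}-4-methyl-5,6-dihydro-2H-pyran-2-one | O=C1C=C(C)C[C@H](COCc2ccc(OC)cc2)O1 | intermediate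
12 | (6R)-6-{[(4-methoxybenzyl)oxy]methyl}-4-methyl-5,6-dihydro-2H-pyran-2-ol (lactol, anomer mixture, as its aluminium alkoxide) | OC1C=C(C)C[C@H](COCc2ccc(OC)cc2)O1 | intermediate
13 | (2Z,5R)-6-[(4-methoxybenzyl)oxy]-3-methylhex-2-ene-1,5-diol | OC/C=C(C)\C[C@@H](O)COCc1ccc(OC)cc1 | intermediate
14 | (2Z,5R)-1,5-bis[(tert-butyldimethylsilyl)oxy]-6-[(4-methoxybenzyl)oxy]-3-methylhex-2-ene | CC(C)(C)[Si](C)(C)OC/C=C(C)\C[C@@H](O[Si](C)(C)C(C)(C)C)COCc1ccc(OC)cc1 | intermediate
15 | (2R,4Z)-2,6-bis[(tert-butyldimethylsilyl)oxy]-4-methylhex-4-en-1-ol | CC(C)(C)[Si](C)(C)OC/C=C(C)\C[C@@H](O[Si](C)(C)C(C)(C)C)CO | intermediate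
16 | (2R,4Z)-2,6-bis[(tert-butyldimethylsilyl)oxy]-4-methylhex-4-enal | CC(C)(C)[Si](C)(C)OC/C=C(C)\C[C@@H](O[Si](C)(C)C(C)(C)C)C=O | intermediate
17 | (2R,4Z)-2,6-bis[(tert-butyldimethylsilyl)oxy]-4-methylhex-4-enoic acid | CC(C)(C)[Si](C)(C)OC/C=C(C)\C[C@@H](O[Si](C)(C)C(C)(C)C)C(=O)O | intermediate
18 | methyl (2R,4Z)-2,6-bis[(tert-butyldimethylsilyl)oxy]-4-methylhex-4-enoate | CC(C)(C)[Si](C)(C)OC/C=C(C)\C[C@@H](O[Si](C)(C)C(C)(C)C)C(=O)OC | intermediate
19 | methyl (2R,4Z)-2-[(tert-butyldimethylsilyl)oxy]-6-hydroxy-4-methylhex-4-enoate | OC/C=C(C)\C[C@@H](O[Si](C)(C)C(C)(C)C)C(=O)OC | intermediate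
20 | methyl (2R,4Z)-2-[(tert-butyldimethylsilyl)oxy]-4-methyl-6-oxohex-4-enoate | O=C/C=C(C)\C[C@@H](O[Si](C)(C)C(C)(C)C)C(=O)OC | intermediate
21 | 3-bromofuran | Brc1ccoc1 | starting material
22 | 4-bromofuran-2-carbaldehyde | O=Cc1cc(Br)co1 | starting material
23 | furan-3-yllithium | [Li]c1ccoc1 | intermediate
24 | (4-bromofuran-2-yl)(furan-3-yl)methanol (racemic) | OC(c1ccoc1)c1cc(Br)co1 | intermediate
25 | 4-bromo-2-(furan-3-ylmethyl)furan | Brc1coc(Cc2ccoc2)c1 | intermediate
26 | oxetane | C1COC1 | starting material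
27 | [5-(furan-3-ylmethyl)furan-3-yl]lithium | [Li]c1coc(Cc2ccoc2)c1 | intermediate
28 | 3-[5-(furan-3-ylmethyl)furan-3-yl]propan-1-ol | OCCCc1coc(Cc2ccoc2)c1 | intermediate
29 | 3-[5-(furan-3-ylmethyl)furan-3-yl]propanal | O=CCCc1coc(Cc2ccoc2)c1 | intermediate
30 | ethyl 2-(triphenylphosphoranylidene)propanoate | CCOC(=O)C(C)=P(c1ccccc1)(c1ccccc1)c1ccccc1 | starting material
31 | ethyl (2E)-5-[5-(furan-3-ylmethyl)furan-3-yl]-2-methylpent-2-enoate | CCOC(=O)/C(C)=C/CCc1coc(Cc2ccoc2)c1 | intermediate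
32 | (2E)-5-[5-(furan-3-ylmethyl)furan-3-yl]-2-methylpent-2-en-1-ol | OC/C(C)=C/CCc1coc(Cc2ccoc2)c1 | intermediate
33 | 4-[(3E)-5-bromo-4-methylpent-3-en-1-yl]-2-(furan-3-ylmethyl)furan | BrC/C(C)=C/CCc1coc(Cc2ccoc2)c1 | intermediate
34 | tributyl{(2E)-5-[5-(furan-3-ylmethyl)furan-3-yl]-2-methylpent-2-en-1-yl}phosphonium bromide | CCCC[P+](CCCC)(CCCC)C/C(C)=C/CCc1coc(Cc2ccoc2)c1.[Br-] | intermediate
35 | tributyl{(2E)-5-[5-(furan-3-ylmethyl)furan-3-yl]-2-methylpent-2-en-1-ylidene}phosphorane (ylide of 34) | CCCC[P+](CCCC)(CCCC)[CH-]/C(C)=C/CCc1coc(Cc2ccoc2)c1 | intermediate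
36 | methyl (2R,4Z,6E,8E)-2-[(tert-butyldimethylsilyl)oxy]-11-[5-(furan-3-ylmethyl)furan-3-yl]-4,8-dimethylundeca-4,6,8-trienoate | COC(=O)[C@H](O[Si](C)(C)C(C)(C)C)C\C(C)=C/C=C/C(C)=C/CCc1coc(Cc2ccoc2)c1 | intermediate
37 | methyl (2R,4Z,6E,8E)-11-[5-(furan-3-ylmethyl)furan-3-yl]-2-hydroxy-4,8-dimethylundeca-4,6,8-trienoate | COC(=O)[C@H](O)C\C(C)=C/C=C/C(C)=C/CCc1coc(Cc2ccoc2)c1 | intermediate
38 | propanoic anhydride | CCC(=O)OC(=O)CC | starting material
39 | methyl (2R,4Z,6E,8E)-11-[5-(furan-3-ylmethyl)furan-3-yl]-4,8-dimethyl-2-(propanoyloxy)undeca-4,6,8-trienoate | COC(=O)[C@H](OC(=O)CC)C\C(C)=C/C=C/C(C)=C/CCc1coc(Cc2ccoc2)c1 | intermediate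
40 | (5R)-5-{(2Z,4E,6E)-9-[5-(furan-3-ylmethyl)furan-3-yl]-2,6-dimethylnona-2,4,6-trien-1-yl}-4-hydroxy-3-methylfuran-2(5H)-one | CC1=C(O)[C@@H](C\C(C)=C/C=C/C(C)=C/CCc2coc(Cc3ccoc3)c2)OC1=O | target

**Totals**

Total step count: 24. Longest linear sequence: 16 steps (steps 1–12, then 21–24); the western branch is steps 13–20.

**Three steps most likely to fail**

Step 14 (acid-mediated deoxygenation; the furfuryl cation may alkylate another furan and oligomerise). The fallback sets out from 24 and comes back at 25. MnO2 in CH2Cl2 at rt oxidises the doubly activated carbinol to (4-bromofuran-2-yl)(furan-3-yl)methanone F1. N2H4·H2O in diethylene glycol converts it into [(4-bromofuran-2-yl)(furan-3-yl)methylidene]hydrazine F2. Heating with KOH at 180–195 °C (Huang-Minlon form of the Wolff–Kishner reduction) expels nitrogen and gives 25 under purely basic conditions, so no furfuryl cation is formed.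

Step 21 (E/Z ratio of the new alkene, and Z→E drift of enal 20 under the basic ylide). The fallback sets out from 33 (with 20 as partner) and comes back at 36. Arbuzov reaction of 33 with P(OEt)3 (neat, 120 °C) gives diethyl {(2E)-5-[5-(furan-3-ylmethyl)furan-3-yl]-2-methylpent-2-en-1-yl}phosphonate F3. Deprotonation with LiN(SiMe3)2 in THF at −78 °C gives the lithiated phosphonate F4. F4 adds to 20 in a Horner–Wadsworth–Emmons olefination, whose reversible addition and syn-elimination favour the E-alkene, to give 36.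

Step 24 (Dieckmann closure on the full polyene; risk of C5 epimerisation or O→C acyl shift through the α-acyloxy ester enolate). The fallback sets out from 36 and comes back at 40. Methyl propanoate and LiN(iPr)2 in THF at −78 °C give lithium 1-methoxyprop-1-en-1-olate F5 (3 equiv.). Its intermolecular Claisen condensation with the methyl ester of 36 (−78 → −40 °C) gives methyl (4R,6Z,8E,10E)-4-[(tert-butyldimethylsilyl)oxy]-13-[5-(furan-3-ylmethyl)furan-3-yl]-2,6,10-trimethyl-3-oxotrideca-6,8,10-trienoate F6 (C2 epimers, immaterial; held as its enolate, which shields the C4 centre). Bu4NF in THF then removes the silyl group, the freed C4 hydroxyl lactonises onto the methyl ester, and acidification to pH 3 gives 40.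

**Further compounds**

F1 | step 14 | (4-bromofuran-2-yl)(furan-3-yl)methanone | O=C(c1ccoc1)c1cc(Br)co1
F2 | step 14 | [(4-bromofuran-2-yl)(furan-3-yl)methylidene]hydrazine | NN=C(c1ccoc1)c1cc(Br)co1
F3 | step 21 | diethyl {(2E)-5-[5-(furan-3-ylmethyl)furan-3-yl]-2-methylpent-2-en-1-yl}phosphonate | CCOP(=O)(OCC)C/C(C)=C/CCc1coc(Cc2ccoc2)c1
F4 | step 21 | lithiated phosphonate of F3 | [Li+].CCOP(=O)(OCC)[CH-]/C(C)=C/CCc1coc(Cc2ccoc2)c1
F5 | step 24 | lithium 1-methoxyprop-1-en-1-olate | [Li+].CC=C([O-])OC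
F6 | step 24 | methyl (4R,6Z,8E,10E)-4-[(tert-butyldimethylsilyl)oxy]-13-[5-(furan-3-ylmethyl)furan-3-yl]-2,6,10-trimethyl-3-oxotrideca-6,8,10-trienoate | COC(=O)C(C)C(=O)[C@H](O[Si](C)(C)C(C)(C)C)C\C(C)=C/C=C/C(C)=C/CCc1coc(Cc2ccoc2)c1
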